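**Plan**
Retrosynthesis: the C6 acetate is cut first (C6–O), then both tiglate C–O bonds, then the C2–CH2OH bond; the C4 oxygen is traced back to a C4 acetyl group; last, the ring is cut at C3–C4 and C5–C6.
Enabling feature: the cyclohex-2-en-1-one ring itself. C1=O with C2=C3 on one side and the C6 methylene on the other is the retron of a 1-amino-3-siloxybuta-1,3-diene (termini C3 and C6), and the C4/C5 pair maps onto (E)-5-methylhex-3-en-2-one.
Forward: one [4+2] cycloaddition builds the only ring and, after loss of the amine, the enone; then acetyl to hydroxyl at C4, hydroxymethylation at C2, double esterification, and acetoxylation at C6.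
Stereochemistry: C5 comes from the C2-symmetric pyrrolidine on the diene (face selection) together with endo approach; C4 arrives trans to C5 from the E-alkene and is inverted when the tiglate is put on; C6 is set last by attack anti to the C4 and C5 substituents.

Key step: step 3

Assumption: the (2S,5S)-2,5-diphenylpyrrolidine auxiliary is taken to expose the diene face that leads to the (5S)-configured cycloadduct; should the sense of induction be the opposite, the (2R,5R)-amine is used and nothing else changes.

**Step 1**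
Reactants: 1 (3E)-4-methoxybut-3-en-2-one; 2 (2S,5S)-2,5-diphenylpyrrolidine
Product: 3 (3E)-4-[(2S,5S)-2,5-diphenylpyrrolidin-1-yl]but-3-en-2-one
Conditions: toluene, 60 °C, MeOH distilled off
Reagents that add atoms: none
Why: Vinylogous transamination (conjugate addition–elimination) of the β-methoxy enone by the secondary amine should give the E-enaminone; the auxiliary stereocentres are untouched.

**Step 2**
Reactants: 3 (3E)-4-[(2S,5S)-2,5-diphenylpyrrolidin-1-yl]but-3-en-2-one
Product: 4 (2S,5S)-1-[(1E)-3-{[tert-butyl(dimethyl)silyl]oxy}buta-1,3-dien-1-yl]-2,5-diphenylpyrrolidine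
Conditions: KN(SiMe3)2, THF, −78 °C; then TBSCl, −78 °C to rt
Reagents that add atoms: tert-butyldimethylsilyl chloride, CC(C)(C)[Si](C)(C)Cl
Why: Kinetic enolisation of the methyl group (the only acidic C–H of the vinylogous amide) followed by O-silylation should give the 1-amino-3-siloxy diene.

**Step 3**
Reactants: 4 (2S,5S)-1-[(1E)-3-{[tert-butyl(dimethyl)silyl]oxy}buta-1,3-dien-1-yl]-2,5-diphenylpyrrolidine; 5 (3E)-5-methylhex-3-en-2-one
Product: 7 (4R,5S)-4-acetyl-5-(propan-2-yl)cyclohex-2-en-1-one, via silyl enol ether cycloadduct 6 (not isolated)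
Conditions: toluene, 60 °C, sealed tube; then 10% aq. HF, MeCN, 0 °C to rt; basic extraction returns 2
Reagents that add atoms: none
Why: A concerted, asynchronous, normal-demand Diels–Alder reaction is expected, in which the amino and siloxy donors both place the largest HOMO coefficient on the CH2 terminus (future C6), so it bonds to the enone β-carbon (future C5) while the nitrogen-bearing terminus (future C3) bonds to the α-carbon (future C4). The closest known reaction type is the cycloaddition of chiral 1-amino-3-siloxybutadienes with acrylates, enals and enones to give 4- and 4,5-substituted cyclohexenones. The six-membered ring closes in an intermolecular [4+2] mode, suprafacial on both partners, so the E-geometry of 5 is carried over as the trans relation of the C4 acetyl and C5 isopropyl groups. The absolute configuration at C5 (S) and C4 (R) is controlled by the C2-symmetric pyrrolidine, which shields one diene face, together with endo approach of the acetyl group, which decides which enone face is paired with the open diene face. Aqueous HF then cleaves the silyl enol ether and the resulting β-amino ketone loses the auxiliary by E1cB elimination, which unveils C2=C3 and destroys the C3 stereocentre. The step needs regio-, endo and facial selectivity, which are secured by the 1-amino/3-siloxy substitution, secondary overlap of the acetyl group and the auxiliary, and the trans C4/C5 arrangement is also the thermodynamic one, so enolisation at C4 cannot erode it.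

**Step 4**
Reactants: 7 (4R,5S)-4-acetyl-5-(propan-2-yl)cyclohex-2-en-1-one
Product: 8 (4R,5S)-4-(acetyloxy)-5-(propan-2-yl)cyclohex-2-en-1-one
Conditions: mCPBA, NaHCO3, CH2Cl2, 0 °C to rt
Reagents that add atoms: 3-chloroperoxybenzoic acid, OOC(=O)c1cccc(Cl)c1
Why: Baeyer–Villiger oxidation, in which the secondary allylic C4 should migrate in preference to methyl with retention of configuration, while the conjugated C1 carbonyl and the electron-poor C2=C3 bond react much more slowly with peracid.

**Step 5**
Reactants: 8 (4R,5S)-4-(acetyloxy)-5-(propan-2-yl)cyclohex-2-en-1-one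
Product: 9 (4R,5S)-4-hydroxy-5-(propan-2-yl)cyclohex-2-en-1-one
Conditions: K2CO3 (0.2 equiv), MeOH, 0 °C, short contact time
Reagents that add atoms: none
Why: Base-catalysed transesterification of the allylic acetate with methanol should free the C4 hydroxyl without touching the C–O bond, so the configuration is kept.

**Step 6**
Reactants: 9 (4R,5S)-4-hydroxy-5-(propan-2-yl)cyclohex-2-en-1-one; 10 formaldehyde
Product: 11 (4S,5S)-4-hydroxy-2-(hydroxymethyl)-5-(propan-2-yl)cyclohex-2-en-1-one
Conditions: 37% aq. HCHO, DMAP (0.3 equiv), THF–H2O, rt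
Reagents that add atoms: none
Why: Morita–Baylis–Hillman hydroxymethylation: DMAP adds to C3, the enolate adds to formaldehyde through C2, and loss of DMAP restores the enone; no stereocentre is involved (the C4 descriptor changes only because of ligand priorities).

**Step 7**
Reactants: 11 (4S,5S)-4-hydroxy-2-(hydroxymethyl)-5-(propan-2-yl)cyclohex-2-en-1-one; 12 tiglic acid, (2E)-2-methylbut-2-enoic acid
Product: 13 (4R,5S)-4-{[(2E)-2-methylbut-2-enoyl]oxy}-2-({[(2E)-2-methylbut-2-enoyl]oxy}methyl)-5-(propan-2-yl)cyclohex-2-en-1-one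
Conditions: 12 (3 equiv), PPh3 (3 equiv), DIAD (3 equiv), toluene, 0 °C to rt
Reagents that add atoms: none
Why: Double Mitsunobu esterification: both hydroxyls are activated as oxyphosphonium ions and displaced by tiglate, at the primary carbon without stereochemical consequence and at C4 by SN2 with inversion, which should place the C4 ester cis to the isopropyl group (the same inversion that turns menthol into neomenthyl esters).

**Step 8**
Reactants: 13 (4R,5S)-4-{[(2E)-2-methylbut-2-enoyl]oxy}-2-({[(2E)-2-methylbut-2-enoyl]oxy}methyl)-5-(propan-2-yl)cyclohex-2-en-1-one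
Product: 14 (4S,5S,6R)-6-(acetyloxy)-4-{[(2E)-2-methylbut-2-enoyl]oxy}-2-({[(2E)-2-methylbut-2-enoyl]oxy}methyl)-5-(propan-2-yl)cyclohex-2-en-1-one
Conditions: Mn(OAc)3·2H2O (2.5 equiv), benzene–AcOH (10:1), reflux with removal of water
Reagents that add atoms: manganese triacetate, CC(=O)[O-].CC(=O)[O-].CC(=O)[O-].[Mn+3]
Why: α′-Acetoxylation of an enone by trivalent manganese: the manganese enolate can form only toward C6 and should deliver acetate anti to the C5 isopropyl group and the pseudoaxial C4 ester, which gives the 6R centre (acetate trans to isopropyl).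

**Compound list**
1 | (3E)-4-methoxybut-3-en-2-one | CO/C=C/C(C)=O | starting material
2 | (2S,5S)-2,5-diphenylpyrrolidine | N1[C@H](c2ccccc2)CC[C@H]1c1ccccc1 | starting material
3 | (3E)-4-[(2S,5S)-2,5-diphenylpyrrolidin-1-yl]but-3-en-2-one | CC(=O)/C=C/N1[C@H](c2ccccc2)CC[C@H]1c1ccccc1 | intermediate
4 | (2S,5S)-1-[(1E)-3-{[tert-butyl(dimethyl)silyl]oxy}buta-1,3-dien-1-yl]-2,5-diphenylpyrrolidine | C=C(O[Si](C)(C)C(C)(C)C)/C=C/N1[C@H](c2ccccc2)CC[C@H]1c1ccccc1 | intermediate
5 | (3E)-5-methylhex-3-en-2-one | CC(=O)/C=C/C(C)C | starting material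
6 | 1-[(1S,2R,6S)-4-{[tert-butyl(dimethyl)silyl]oxy}-2-[(2S,5S)-2,5-diphenylpyrrolidin-1-yl]-6-(propan-2-yl)cyclohex-3-en-1-yl]ethan-1-one (endo cycloadduct; amino and acetyl cis, acetyl and isopropyl trans) | CC(C)(C)[Si](C)(C)OC1=C[C@@H](N2[C@H](c3ccccc3)CC[C@H]2c2ccccc2)[C@@H](C(C)=O)[C@H](C(C)C)C1 | intermediate
7 | (4R,5S)-4-acetyl-5-(propan-2-yl)cyclohex-2-en-1-one | O=C1C=C[C@@H](C(C)=O)[C@H](C(C)C)C1 | intermediate
8 | (4R,5S)-4-(acetyloxy)-5-(propan-2-yl)cyclohex-2-en-1-one | O=C1C=C[C@@H](OC(C)=O)[C@H](C(C)C)C1 | intermediate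
9 | (4R,5S)-4-hydroxy-5-(propan-2-yl)cyclohex-2-en-1-one | O=C1C=C[C@@H](O)[C@H](C(C)C)C1 | intermediate
10 | formaldehyde | C=O | starting material
11 | (4S,5S)-4-hydroxy-2-(hydroxymethyl)-5-(propan-2-yl)cyclohex-2-en-1-one | OCC1=C[C@@H](O)[C@H](C(C)C)CC1=O | intermediate
12 | tiglic acid, (2E)-2-methylbut-2-enoic acid | C/C=C(\C)C(=O)O | starting material
13 | (4R,5S)-4-{[(2E)-2-methylbut-2-enoyl]oxy}-2-({[(2E)-2-methylbut-2-enoyl]oxy}methyl)-5-(propan-2-yl)cyclohex-2-en-1-one | C/C=C(\C)C(=O)OCC1=C[C@H](OC(=O)/C(C)=C/C)[C@H](C(C)C)CC1=O | intermediate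
14 | (4S,5S,6R)-6-(acetyloxy)-4-{[(2E)-2-methylbut-2-enoyl]oxy}-2-({[(2E)-2-methylbut-2-enoyl]oxy}methyl)-5-(propan-2-yl)cyclohex-2-en-1-one | C/C=C(\C)C(=O)OCC1=C[C@H](OC(=O)/C(C)=C/C)[C@H](C(C)C)[C@@H](OC(C)=O)C1=O | target

**Step count and risks**
Total step count: 8. Longest linear sequence: 8 steps (from 1 and 2 to 14).

Steps most likely to fail:

1. Step 3. The β-branched enone may add slowly, so that the temperature needed erodes facial selectivity or the diene is lost by hydrolysis before it reacts. Fallback, setting out from F11 (made by the method of steps 1 and 2 from whichever enantiomer of trans-2,5-diphenylpyrrolidine delivers the (1S,2R,6S) adduct): the diene is combined with the more reactive (2E)-4-methylpent-2-enal at or below room temperature, which should give the aldehyde cycloadduct F1. MeMgBr (THF, −78 °C) is added to the formyl group to give the carbinol cycloadduct F2 as a mixture of carbinol epimers. Aqueous HF in MeCN then releases the auxiliary and gives the hydroxyethyl enone F3. Oxidation of the secondary alcohol with 1,1,1-triacetoxy-1,1-dihydro-1,2-benziodoxol-3(1H)-one in CH2Cl2 comes back to the route at 7.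

2. Step 4. The peracid may attack the enone, or the γ-acyl enone may enolise toward C4 so that the acetyl group reacts as its enol and chemoselectivity is lost. Fallback, setting out from 4, in which the C4 oxygen is introduced by vinylogous oxidation instead of acyl migration: cycloaddition with ethyl (2E)-4-methylpent-2-enoate gives the ester cycloadduct F4, and aqueous HF gives the keto ester F5. Saponification (LiOH, THF–H2O) gives the keto acid F6, a vinylogous β-keto acid that should lose CO2 on warming to give the enone F7. Isopropenyl acetate with TsOH gives the linear dienyl acetate F8. mCPBA should epoxidise its C3=C4 bond anti to the isopropyl group, and collapse of the epoxide on work-up comes back to the route at 9.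

3. Step 7. At the hindered C4 the oxyphosphonium ion may eliminate toward a dienone and then a phenol, or the activated primary allylic position may be attacked in the SN2′ sense. Fallback, setting out from 11, in which the two esterifications are separated: tigloyl chloride (1 equiv) with 2,4,6-collidine in CH2Cl2 at −78 °C acylates the primary hydroxyl selectively to give the primary mono-tiglate F9. MsCl and Et3N give the mesylate F10. Displacement with cesium tiglate (from 12 and Cs2CO3) and 18-crown-6 in toluene at 60 °C proceeds with inversion and comes back to the route at 13.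

**Further compounds**
F1 | step 3 | (1S,2R,6S)-4-{[tert-butyl(dimethyl)silyl]oxy}-2-(trans-2,5-diphenylpyrrolidin-1-yl)-6-(propan-2-yl)cyclohex-3-ene-1-carbaldehyde | CC(C)(C)[Si](C)(C)OC1=C[C@@H](N2C(c3ccccc3)CCC2c2ccccc2)[C@@H](C=O)[C@H](C(C)C)C1
F2 | step 3 | 1-hydroxyethyl analogue of cycloadduct F1 (carbinol epimers, ring stereocentres arranged as in F1) | CC(C)(C)[Si](C)(C)OC1=C[C@@H](N2C(c3ccccc3)CCC2c2ccccc2)[C@@H](C(C)O)[C@H](C(C)C)C1
F3 | step 3 | (4R,5S)-4-(1-hydroxyethyl)-5-(propan-2-yl)cyclohex-2-en-1-one (carbinol epimers) | O=C1C=C[C@@H](C(C)O)[C@H](C(C)C)C1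
F4 | step 4 | ethyl (1S,2R,6S)-4-{[tert-butyl(dimethyl)silyl]oxy}-2-[(2S,5S)-2,5-diphenylpyrrolidin-1-yl]-6-(propan-2-yl)cyclohex-3-ene-1-carboxylate | CC(C)(C)[Si](C)(C)OC1=C[C@@H](N2[C@H](c3ccccc3)CC[C@H]2c2ccccc2)[C@@H](C(=O)OCC)[C@H](C(C)C)C1
F5 | step 4 | ethyl (1R,6S)-4-oxo-6-(propan-2-yl)cyclohex-2-ene-1-carboxylate | O=C1C=C[C@@H](C(=O)OCC)[C@H](C(C)C)C1
F6 | step 4 | (1R,6S)-4-oxo-6-(propan-2-yl)cyclohex-2-ene-1-carboxylic acid | O=C1C=C[C@@H](C(=O)O)[C@H](C(C)C)C1
F7 | step 4 | (5S)-5-(propan-2-yl)cyclohex-2-en-1-one | O=C1C=CC[C@H](C(C)C)C1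
F8 | step 4 | (5S)-5-(propan-2-yl)cyclohexa-1,3-dien-1-yl acetate | CC(=O)OC1=CC=C[C@H](C(C)C)C1
F9 | step 7 | [(3S,4S)-3-hydroxy-6-oxo-4-(propan-2-yl)cyclohex-1-en-1-yl]methyl (2E)-2-methylbut-2-enoate | C/C=C(\C)C(=O)OCC1=C[C@@H](O)[C@H](C(C)C)CC1=O
F10 | step 7 | [(3S,4S)-3-[(methanesulfonyl)oxy]-6-oxo-4-(propan-2-yl)cyclohex-1-en-1-yl]methyl (2E)-2-methylbut-2-enoate | C/C=C(\C)C(=O)OCC1=C[C@@H](OS(C)(=O)=O)[C@H](C(C)C)CC1=O
F11 | step 3 | trans-1-[(1E)-3-{[tert-butyl(dimethyl)silyl]oxy}buta-1,3-dien-1-yl]-2,5-diphenylpyrrolidine (one enantiomer; hand of the auxiliary not drawn here or in F1 and F2) | C=C(O[Si](C)(C)C(C)(C)C)/C=C/N1C(c2ccccc2)CCC1c1ccccc1
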